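**Strategy.** Ring B is disconnected last, at C5–C6 and C9=C10, from a preformed ring A enone. A Robinson-type annulation of the kinetic C5 dienolate of a 4-silyloxy-5,6-dimethylcyclohex-2-enone with an α-silyl vinyl ketone closes ring B (C5, C6, C7, C8, C9, C10). It sets quaternary C5 anti to the C4 methyl and, because C10 is already an enone carbonyl, delivers the C1=C2–C10=C9–C8=O dienone in the same operation. The step exploits the 1,5-relationship of C8=O and C10 across C5. The all-cis O3/Me4/Me5 triad of ring A maps onto meso all-cis-2,3-dimethylcyclohexane-1,4-diol from 2,3-dimethylhydroquinone. Isopropylidenation and esterification finish the synthesis.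

Key step: step 7

Numbering used in the text (eremophilane): ring A = C1, C2, C3 (ester oxygen), C4 (methyl), C5 (quaternary, methyl), C10; ring B = C5, C6, C7 (isopropylidene), C8 (ketone), C9, C10.

Assumption: compounds 1, 9, 16 and 17 are taken as purchasable.

Step 1
Reactants: 1 2,3-dimethylbenzene-1,4-diol (2,3-dimethylhydroquinone)
Product: 2 (1R,2S,3R,4S)-2,3-dimethylcyclohexane-1,4-diol (all-cis meso diol)
Conditions: H2 (50 bar), 5% Rh/Al2O3, iPrOH, 25 °C; recrystallisation
Reagents that add atoms: none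
Why: Heterogeneous arene hydrogenation delivers all hydrogens from the catalyst-bound face, so both hydroxyls and both methyls should end up all-cis (meso), with rhodium at low temperature limiting C–O hydrogenolysis.

Step 2
Reactants: 2 (1R,2S,3R,4S)-2,3-dimethylcyclohexane-1,4-diol
Product: 3 (1R,2S,3R,4S)-4-hydroxy-2,3-dimethylcyclohexyl acetate
Conditions: Candida antarctica lipase B (immobilised), vinyl acetate, tBuOMe, 30 °C
Reagents that add atoms: vinyl acetate, CC(=O)OC=C
Why: Lipase-catalysed transesterification desymmetrises the meso diol; by the empirical rule for secondary alcohols the (R)-carbinol (larger CH(CH3) side, smaller CH2 side) should be acylated, which fixes the absolute configuration of the future C3 and C4.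

Step 3
Reactants: 3 (1R,2S,3R,4S)-4-hydroxy-2,3-dimethylcyclohexyl acetate
Product: 4 (1R,2S,3R,4S)-4-[(tert-butyldimethylsilyl)oxy]-2,3-dimethylcyclohexyl acetate
Conditions: TBSCl, imidazole, DMF, 25 °C
Reagents that add atoms: tert-butyldimethylsilyl chloride, CC(C)(C)[Si](C)(C)Cl
Why: Standard silyl ether formation protects the future C3 oxygen for the three enolate steps that follow.

Step 4
Reactants: 4 (1R,2S,3R,4S)-4-[(tert-butyldimethylsilyl)oxy]-2,3-dimethylcyclohexyl acetate
Product: 5 (1R,2S,3R,4S)-4-[(tert-butyldimethylsilyl)oxy]-2,3-dimethylcyclohexan-1-ol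
Conditions: K2CO3, MeOH, 25 °C
Reagents that add atoms: none
Why: Base-catalysed transesterification (methanolysis) removes the acetate while the secondary silyl ether is stable.

Step 5
Reactants: 5 (1R,2S,3R,4S)-4-[(tert-butyldimethylsilyl)oxy]-2,3-dimethylcyclohexan-1-ol
Product: 6 (2S,3R,4S)-4-[(tert-butyldimethylsilyl)oxy]-2,3-dimethylcyclohexan-1-one
Conditions: Dess–Martin periodinane, CH2Cl2, 0 → 25 °C
Reagents that add atoms: none
Why: Dess–Martin oxidation gives the ketone (future C10) under near-neutral conditions; the α-methyl centre needs no protection from epimerisation because it becomes an enolate carbon in step 7.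

Step 6
Reactants: 6 (2S,3R,4S)-4-[(tert-butyldimethylsilyl)oxy]-2,3-dimethylcyclohexan-1-one
Product: 8 (4S,5R,6S)-4-[(tert-butyldimethylsilyl)oxy]-5,6-dimethylcyclohex-2-en-1-one, via sulfilimine adduct 7 (not isolated)
Conditions: LiN(iPr)2, THF, −78 °C; then N-tert-butylbenzenesulfinimidoyl chloride, −78 °C
Reagents that add atoms: none
Why: Kinetic enolisation at the CH2 α-carbon followed by one-pot enolate dehydrogenation (sulfenylation at sulfur, then syn-elimination of the sulfilimine) should place the new double bond at C1=C2 only.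

Step 7
Reactants: 8 (4S,5R,6S)-4-[(tert-butyldimethylsilyl)oxy]-5,6-dimethylcyclohex-2-en-1-one; 9 3-(trimethylsilyl)but-3-en-2-one
Product: 11 (4aR,5R,6S)-6-[(tert-butyldimethylsilyl)oxy]-4a,5-dimethyl-4,4a,5,6-tetrahydronaphthalen-2(3H)-one, via Michael adduct 10 (not isolated)
Conditions: LiN(iPr)2, THF, −78 °C; 9, −78 → −20 °C; then KOH, MeOH, 0 → 25 °C
Reagents that add atoms: none
Why: LiN(iPr)2 removes the α′ proton at C5 kinetically to give the cross-conjugated lithium dienolate, which adds in Michael fashion to the α-silyl enone 9 (C5–C6 bond); silicon stabilises the adduct enolate and suppresses polymerisation and proton scrambling. Methanolic KOH then removes silicon, the methyl ketone enolate (C9) attacks the ring A enone carbonyl C10 in a 6-(enolexo)-exo-trig aldol closure of ring B, and dehydration gives C9=C10 in conjugation with C1=C2. The closest known reaction type is the Robinson annulation in its α-silyl vinyl ketone variant for regiodefined lithium enolates. The only new stereocentre, quaternary C5, is controlled by the adjacent C4 methyl, which should sit pseudo-axial in the dienolate to avoid allylic 1,2-strain with the C5 methyl, so the acceptor enters anti to it and the C5 methyl ends cis to the C4 methyl and the C3 oxygen. The step needs α′- over γ-deprotonation (secured by the kinetic amide base at −78 °C and the bulky silyl ether next to C3–H) and C- over O-alkylation (secured by the soft Michael acceptor).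

Step 8
Reactants: 11 (4aR,5R,6S)-6-[(tert-butyldimethylsilyl)oxy]-4a,5-dimethyl-4,4a,5,6-tetrahydronaphthalen-2(3H)-one
Product: 12 (4aR,5R,6S)-6-[(tert-butyldimethylsilyl)oxy]-3-(2-hydroxypropan-2-yl)-4a,5-dimethyl-4,4a,5,6-tetrahydronaphthalen-2(3H)-one (mixture at C3 of the naphthalenone)
Conditions: LiN(iPr)2, THF, −78 °C; ZnCl2; acetone, −78 → −40 °C; NH4Cl (aq)
Reagents that add atoms: acetone, CC(C)=O
Why: Directed aldol addition: kinetic α′-deprotonation at C7 (the only sp3 α-carbon) and transmetalation to the zinc enolate should hold the acetone adduct against retro-aldol; the new centre at C7 is removed in step 9.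

Step 9
Reactants: 12 (4aR,5R,6S)-6-[(tert-butyldimethylsilyl)oxy]-3-(2-hydroxypropan-2-yl)-4a,5-dimethyl-4,4a,5,6-tetrahydronaphthalen-2(3H)-one
Product: 14 (4aR,5R,6S)-6-[(tert-butyldimethylsilyl)oxy]-4a,5-dimethyl-3-(propan-2-ylidene)-4,4a,5,6-tetrahydronaphthalen-2(3H)-one, via tertiary mesylate 13 (not isolated)
Conditions: MsCl, Et3N, CH2Cl2, 0 °C; then DBU, 25 °C
Reagents that add atoms: none
Why: Mesylation (through sulfene) and E1cB elimination through the C7 enolate should give the conjugated tetrasubstituted C7=C11 alkene in preference to the isopropenyl isomer.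

Step 10
Reactants: 14 (4aR,5R,6S)-6-[(tert-butyldimethylsilyl)oxy]-4a,5-dimethyl-3-(propan-2-ylidene)-4,4a,5,6-tetrahydronaphthalen-2(3H)-one
Product: 15 (4aR,5R,6S)-6-hydroxy-4a,5-dimethyl-3-(propan-2-ylidene)-4,4a,5,6-tetrahydronaphthalen-2(3H)-one
Conditions: HF·pyridine, THF, 0 → 25 °C
Reagents that add atoms: none
Why: Fluoride-mediated desilylation under mildly acidic conditions avoids base-induced deconjugation of the cross-conjugated trienone.

Step 11
Reactants: 16 (S)-2-methylbutan-1-ol; 17 triethyl (E)-4-phosphonocrotonate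
Product: 19 ethyl (2E,4E,6S)-6-methylocta-2,4-dienoate, via (S)-2-methylbutanal 18 (not isolated)
Conditions: TEMPO (cat.), KBr (cat.), NaOCl, CH2Cl2/H2O, 0 °C; dried solution of 18 added to 17 and LiN(SiMe3)2, THF, −78 → 0 °C
Reagents that add atoms: none
Why: Nitroxyl-catalysed hypochlorite oxidation should give the α-branched aldehyde without racemisation, and the vinylogous Horner–Wadsworth–Emmons olefination should form the new C4=C5 bond E while the crotonate keeps C2=C3 E; the stereocentre comes from the chiral pool alcohol.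

Step 12
Reactants: 19 ethyl (2E,4E,6S)-6-methylocta-2,4-dienoate
Product: 20 (2E,4E,6S)-6-methylocta-2,4-dienoic acid
Conditions: LiOH, THF/MeOH/H2O, 25 °C; then HCl (aq)
Reagents that add atoms: lithium hydroxide, [Li+].[OH-]
Why: Saponification at room temperature should leave the diene geometry and the remote stereocentre untouched.

Step 13
Reactants: 15 (4aR,5R,6S)-6-hydroxy-4a,5-dimethyl-3-(propan-2-ylidene)-4,4a,5,6-tetrahydronaphthalen-2(3H)-one; 20 (2E,4E,6S)-6-methylocta-2,4-dienoic acid
Product: 21 (1R,2S,8aR)-1,8a-dimethyl-6-oxo-7-(propan-2-ylidene)-1,2,6,7,8,8a-hexahydronaphthalen-2-yl (2E,4E,6S)-6-methylocta-2,4-dienoate (CNP0215744.1)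
Conditions: DCC, DMAP, CH2Cl2, 0 → 25 °C
Reagents that add atoms: none
Why: Steglich esterification acylates the C3 hydroxyl with retention at carbon, so the configuration set in steps 1 and 2 is carried into the target.

**Compound list**

1 | 2,3-dimethylbenzene-1,4-diol | Cc1c(C)c(O)ccc1O | starting material
2 | (1R,2S,3R,4S)-2,3-dimethylcyclohexane-1,4-diol (all-cis, meso) | O[C@H]1CC[C@@H](O)[C@@H](C)[C@H]1C | intermediate
3 | (1R,2S,3R,4S)-4-hydroxy-2,3-dimethylcyclohexyl acetate | O[C@H]1CC[C@@H](OC(C)=O)[C@@H](C)[C@H]1C | intermediate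
4 | (1R,2S,3R,4S)-4-[(tert-butyldimethylsilyl)oxy]-2,3-dimethylcyclohexyl acetate | CC(C)(C)[Si](C)(C)O[C@H]1CC[C@@H](OC(C)=O)[C@@H](C)[C@H]1C | intermediate
5 | (1R,2S,3R,4S)-4-[(tert-butyldimethylsilyl)oxy]-2,3-dimethylcyclohexan-1-ol | CC(C)(C)[Si](C)(C)O[C@H]1CC[C@@H](O)[C@@H](C)[C@H]1C | intermediate
6 | (2S,3R,4S)-4-[(tert-butyldimethylsilyl)oxy]-2,3-dimethylcyclohexan-1-one | CC(C)(C)[Si](C)(C)O[C@H]1CCC(=O)[C@@H](C)[C@H]1C | intermediate
7 | (2S,3R,4S)-4-[(tert-butyldimethylsilyl)oxy]-6-(N-tert-butyl-S-phenylsulfinimidoyl)-2,3-dimethylcyclohexan-1-one (sulfilimine adduct, C6 and S unassigned) | CC(C)(C)[Si](C)(C)O[C@H]1CC(S(=NC(C)(C)C)c2ccccc2)C(=O)[C@@H](C)[C@H]1C | intermediate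
8 | (4S,5R,6S)-4-[(tert-butyldimethylsilyl)oxy]-5,6-dimethylcyclohex-2-en-1-one | CC(C)(C)[Si](C)(C)O[C@H]1C=CC(=O)[C@@H](C)[C@H]1C | intermediate
9 | 3-(trimethylsilyl)but-3-en-2-one | CC(=O)C(=C)[Si](C)(C)C | starting material
10 | (4S,5R,6R)-4-[(tert-butyldimethylsilyl)oxy]-5,6-dimethyl-6-[3-oxo-2-(trimethylsilyl)butyl]cyclohex-2-en-1-one (Michael adduct, silyl-bearing carbon unassigned) | CC(C)(C)[Si](C)(C)O[C@H]1C=CC(=O)[C@](C)(CC(C(C)=O)[Si](C)(C)C)[C@H]1C | intermediate
11 | (4aR,5R,6S)-6-[(tert-butyldimethylsilyl)oxy]-4a,5-dimethyl-4,4a,5,6-tetrahydronaphthalen-2(3H)-one | CC(C)(C)[Si](C)(C)O[C@H]1C=CC2=CC(=O)CC[C@]2(C)[C@H]1C | intermediate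
12 | (4aR,5R,6S)-6-[(tert-butyldimethylsilyl)oxy]-3-(2-hydroxypropan-2-yl)-4a,5-dimethyl-4,4a,5,6-tetrahydronaphthalen-2(3H)-one | CC(C)(C)[Si](C)(C)O[C@H]1C=CC2=CC(=O)C(C(C)(C)O)C[C@]2(C)[C@H]1C | intermediate
13 | 2-[(4aR,5R,6S)-6-[(tert-butyldimethylsilyl)oxy]-4a,5-dimethyl-2-oxo-2,3,4,4a,5,6-hexahydronaphthalen-3-yl]propan-2-yl methanesulfonate | CC(C)(C)[Si](C)(C)O[C@H]1C=CC2=CC(=O)C(C(C)(C)OS(C)(=O)=O)C[C@]2(C)[C@H]1C | intermediate
14 | (4aR,5R,6S)-6-[(tert-butyldimethylsilyl)oxy]-4a,5-dimethyl-3-(propan-2-ylidene)-4,4a,5,6-tetrahydronaphthalen-2(3H)-one | CC(C)(C)[Si](C)(C)O[C@H]1C=CC2=CC(=O)C(=C(C)C)C[C@]2(C)[C@H]1C | intermediate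
15 | (4aR,5R,6S)-6-hydroxy-4a,5-dimethyl-3-(propan-2-ylidene)-4,4a,5,6-tetrahydronaphthalen-2(3H)-one | O[C@H]1C=CC2=CC(=O)C(=C(C)C)C[C@]2(C)[C@H]1C | intermediate
16 | (S)-2-methylbutan-1-ol | CC[C@H](C)CO | starting material
17 | triethyl (E)-4-phosphonocrotonate (ethyl (E)-4-(diethoxyphosphoryl)but-2-enoate) | CCOC(=O)/C=C/CP(=O)(OCC)OCC | starting material
18 | (S)-2-methylbutanal | CC[C@H](C)C=O | intermediate
19 | ethyl (2E,4E,6S)-6-methylocta-2,4-dienoate | CC[C@H](C)/C=C/C=C/C(=O)OCC | intermediate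
20 | (2E,4E,6S)-6-methylocta-2,4-dienoic acid | CC[C@H](C)/C=C/C=C/C(=O)O | intermediate
21 | (1R,2S,8aR)-1,8a-dimethyl-6-oxo-7-(propan-2-ylidene)-1,2,6,7,8,8a-hexahydronaphthalen-2-yl (2E,4E,6S)-6-methylocta-2,4-dienoate | CC[C@H](C)/C=C/C=C/C(=O)O[C@H]1C=CC2=CC(=O)C(=C(C)C)C[C@]2(C)[C@H]1C | target

**Step count.** Total: 13 steps. Longest linear sequence: 11 steps (steps 1 to 10, then step 13); steps 11 and 12 make the acid in a side branch.

**Steps most likely to fail, with fallbacks**

Step 7 (key annulation). The conjugate addition may be sluggish or reversible at the hindered, fully substituted enolate carbon, the enolate may equilibrate by proton transfer, and the basic aldol stage may cause γ-deprotonation next to the silyl ether. The fallback sets out from 6 and comes back at 11. A thermodynamic Robinson annulation of the saturated ketone 6 with methyl vinyl ketone (KOH, EtOH) should react at the more substituted α-carbon, again anti to the C4 methyl, and give the octalone (4aR,5R,6S)-6-[(tert-butyldimethylsilyl)oxy]-4a,5-dimethyl-4,4a,5,6,7,8-hexahydronaphthalen-2(3H)-one F1. Its thermodynamic dienol ether (4aR,5R,6S)-6-[(tert-butyldimethylsilyl)oxy]-4a,5-dimethyl-2-[(trimethylsilyl)oxy]-3,4,4a,5,6,7-hexahydronaphthalene F2 (TMSOTf, Et3N) would then be dehydrogenated with Pd(OAc)2 in MeCN (Saegusa–Ito oxidation) to 11, which places the C1=C2 bond after ring closure instead of before it.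

Step 1 (arene hydrogenation). Facial fidelity may be lost when partly reduced keto tautomers leave and re-bind the catalyst, giving diastereomeric diols, and C–O hydrogenolysis may compete. The fallback sets out from 1 and comes back at 2. Bis-silylation (TBSCl, imidazole) gives 1,4-bis[(tert-butyldimethylsilyl)oxy]-2,3-dimethylbenzene F3, whose aryl silyl ethers cannot tautomerise. Hydrogenation with a rhodium cyclic (alkyl)(amino)carbene catalyst, Rh(CAAC)(COD)Cl, under H2 should give the all-cis ether (1R,2S,3R,4S)-1,4-bis[(tert-butyldimethylsilyl)oxy]-2,3-dimethylcyclohexane F4, and Bu4NF then releases 2.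

Step 2 (enzymatic desymmetrisation). The lipase may discriminate the two enantiotopic hydroxyls poorly, or acylate the hindered carbinols too slowly. The fallback sets out from 2 and comes back at 5, replacing the catalyst by a stoichiometric chiral acid and diastereomer separation. Monoesterification of 2 with (S)-2-methoxy-2-phenylacetic acid (DCC, DMAP) gives two diastereomeric monoesters, separable by chromatography. The one acylated at the (R)-carbinol, (1R,2S,3R,4S)-4-hydroxy-2,3-dimethylcyclohexyl (S)-2-methoxy-2-phenylacetate F5, is silylated (TBSCl, imidazole) to (1R,2S,3R,4S)-4-[(tert-butyldimethylsilyl)oxy]-2,3-dimethylcyclohexyl (S)-2-methoxy-2-phenylacetate F6 and transesterified (K2CO3, MeOH) to 5. The other diastereomer is hydrolysed back to 2 and recycled.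

Further compounds
F1 | step 7 | (4aR,5R,6S)-6-[(tert-butyldimethylsilyl)oxy]-4a,5-dimethyl-4,4a,5,6,7,8-hexahydronaphthalen-2(3H)-one | CC(C)(C)[Si](C)(C)O[C@H]1CCC2=CC(=O)CC[C@]2(C)[C@H]1C
F2 | step 7 | (4aR,5R,6S)-6-[(tert-butyldimethylsilyl)oxy]-4a,5-dimethyl-2-[(trimethylsilyl)oxy]-3,4,4a,5,6,7-hexahydronaphthalene | CC(C)(C)[Si](C)(C)O[C@H]1CC=C2C=C(O[Si](C)(C)C)CC[C@]2(C)[C@H]1C
F3 | step 1 | 1,4-bis[(tert-butyldimethylsilyl)oxy]-2,3-dimethylbenzene | CC(C)(C)[Si](C)(C)Oc1ccc(O[Si](C)(C)C(C)(C)C)c(C)c1C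
F4 | step 1 | (1R,2S,3R,4S)-1,4-bis[(tert-butyldimethylsilyl)oxy]-2,3-dimethylcyclohexane (all-cis, meso) | CC(C)(C)[Si](C)(C)O[C@H]1CC[C@@H](O[Si](C)(C)C(C)(C)C)[C@@H](C)[C@H]1C
F5 | step 2 | (1R,2S,3R,4S)-4-hydroxy-2,3-dimethylcyclohexyl (S)-2-methoxy-2-phenylacetate | O[C@H]1CC[C@@H](OC(=O)[C@@H](OC)c2ccccc2)[C@@H](C)[C@H]1C
F6 | step 2 | (1R,2S,3R,4S)-4-[(tert-butyldimethylsilyl)oxy]-2,3-dimethylcyclohexyl (S)-2-methoxy-2-phenylacetate | CC(C)(C)[Si](C)(C)O[C@H]1CC[C@@H](OC(=O)[C@@H](OC)c2ccccc2)[C@@H](C)[C@H]1C
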